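**Retrosynthetic overview**

1. Target 21 ⇐ protected chromene 19 by fluoride cleavage of the aryl 2-(trimethylsilyl)ethyl ether and weak-acid ketal hydrolysis.
2. 19 ⇐ β-hydroxy phosphine oxide 14 (the O1–C2–C3 unit) + 2-fluorobenzaldehyde 16 (the C8a–C4a–C4 unit) in one anionic [3+3] annulation: O1–C8a by SNAr, then C3=C4 by intramolecular Horner–Wittig olefination.
3. Enabling feature: in the pyran ring (ring B) O1 sits on C8a, ortho to C4a, which carries C4. As a formyl group C4 first activates C8a–F and then accepts the C3 carbanion, and the fully substituted C2 keeps its C–O bond throughout.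
4. 14 ⇐ Sharpless epoxidation and hydride opening (sets C2) of an E-allylic alcohol made by cross-metathesis. The ring diol comes from equatorial hydroxymethylation of (S)-2-allyl-3,3-dimethylcyclohexanone, itself from Pd-catalysed decarboxylative asymmetric allylation.
5. Ring order: the cyclohexane (ring C) is bought as 3-methylcyclohexenone, the arene (ring A) as 2,6-difluoro-4-methylbenzaldehyde, and ring B is closed last.

Key step: step 12

Assumption (chemistry): the (R,R) enantiomer of the ANDEN-phenyl Trost ligand is taken to give the (S)-ketone 3; if the sense is the opposite, the (S,S) ligand is used and nothing else changes.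
Assumption (supply): compounds 1 and 15 and all reagents are taken as commercial.

**Route**

Step 1
Reactants: 1 3-methylcyclohex-2-en-1-one
Product: 2 3,3-dimethylcyclohex-1-en-1-yl prop-2-en-1-yl carbonate
Conditions: Me2CuLi (from MeLi and CuI), Et2O, 0 °C; then TMEDA, allyl chloroformate, THF, −78 °C → rt
Reagents that add atoms: lithium dimethylcuprate [Li+].C[Cu-]C; allyl chloroformate C=CCOC(=O)Cl
Why: Conjugate addition of the Gilman cuprate builds the gem-dimethyl carbon and a regiodefined lithium enolate, which chloroformates acylate on oxygen to give the enol carbonate; no stereocenter is formed.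

Step 2
Reactants: 2 3,3-dimethylcyclohex-1-en-1-yl prop-2-en-1-yl carbonate
Product: 3 (2S)-3,3-dimethyl-2-(prop-2-en-1-yl)cyclohexan-1-one
Conditions: Pd2(dba)3·CHCl3 (2.5 mol %), (R,R)-ANDEN-phenyl Trost ligand (5.5 mol %), 1,4-dioxane, 23 °C
Reagents that add atoms: none
Why: Pd-catalysed decarboxylative asymmetric allylic alkylation (Tsuji–Trost type): loss of CO2 gives a π-allylpalladium enolate ion pair that recombines at the enolate carbon under neutral conditions, so the α-tertiary ketone should not racemise, and the chiral ligand selects the enolate face to set C2 as S.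

Step 3
Reactants: 3 (2S)-3,3-dimethyl-2-(prop-2-en-1-yl)cyclohexan-1-one
Product: 5 (1R,2S)-1-(hydroxymethyl)-3,3-dimethyl-2-(prop-2-en-1-yl)cyclohexan-1-ol, via silylmethyl carbinol 4 (not isolated)
Conditions: (i-PrO)Me2SiCH2MgCl, THF, 0 °C → rt; then KF, KHCO3, 30 % H2O2, THF/MeOH, rt
Reagents that add atoms: (isopropoxydimethylsilyl)methylmagnesium chloride CC(C)O[Si](C)(C)C[Mg]Cl; hydrogen peroxide OO
Why: Tamao nucleophilic hydroxymethylation (Grignard addition, then Tamao–Fleming oxidation of the C–Si bond): in the chair with equatorial allyl the axial C3 methyl blocks axial approach, so the reagent should enter equatorially and the new hydroxyl ends up axial and cis to the allyl group (C1 R).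

Step 4
Reactants: 5 (1R,2S)-1-(hydroxymethyl)-3,3-dimethyl-2-(prop-2-en-1-yl)cyclohexan-1-ol
Product: 6 (5R,6S)-2,2,7,7-tetramethyl-6-(prop-2-en-1-yl)-1,3-dioxaspiro[4.5]decane
Conditions: 2,2-dimethoxypropane, PPTS (cat.), CH2Cl2, rt
Reagents that add atoms: 2,2-dimethoxypropane COC(C)(C)OC
Why: Acid-catalysed transketalisation masks the 1,2-diol as its acetonide against the later hydride, phosphide and amide bases; no stereocenter is touched.

Step 5
Reactants: 6 (5R,6S)-2,2,7,7-tetramethyl-6-(prop-2-en-1-yl)-1,3-dioxaspiro[4.5]decane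
Product: 7 (2E)-2-methyl-4-[(5R,6S)-2,2,7,7-tetramethyl-1,3-dioxaspiro[4.5]decan-6-yl]but-2-enal
Conditions: methacrolein (5 equiv), second-generation Hoveyda–Grubbs catalyst (5 mol %), CH2Cl2, 40 °C
Reagents that add atoms: methacrolein CC(=C)C=O
Why: Olefin cross-metathesis of a terminal alkene with methacrolein should give the trisubstituted enal, with the E isomer favoured thermodynamically.

Step 6
Reactants: 7 (2E)-2-methyl-4-[(5R,6S)-2,2,7,7-tetramethyl-1,3-dioxaspiro[4.5]decan-6-yl]but-2-enal
Product: 8 (2E)-2-methyl-4-[(5R,6S)-2,2,7,7-tetramethyl-1,3-dioxaspiro[4.5]decan-6-yl]but-2-en-1-ol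
Conditions: NaBH4, CeCl3·7H2O, MeOH, −20 °C
Reagents that add atoms: none
Why: Luche reduction is 1,2-selective for the enal and leaves the alkene geometry unchanged.

Step 7
Reactants: 8 (2E)-2-methyl-4-[(5R,6S)-2,2,7,7-tetramethyl-1,3-dioxaspiro[4.5]decan-6-yl]but-2-en-1-ol
Product: 9 [(2R,3R)-2-methyl-3-{[(5R,6S)-2,2,7,7-tetramethyl-1,3-dioxaspiro[4.5]decan-6-yl]methyl}oxiran-2-yl]methanol
Conditions: Ti(OiPr)4 (10 mol %), D-(−)-diethyl tartrate (12 mol %), t-BuOOH, 4 Å MS, CH2Cl2, −20 °C
Reagents that add atoms: tert-butyl hydroperoxide CC(C)(C)OO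
Why: Katsuki–Sharpless asymmetric epoxidation: the titanium tartrate complex delivers oxygen to one face of the allylic alcohol under reagent control (the ring stereocenters are remote), and D-(−)-tartrate should give the (2R,3R)-epoxide.

Step 8
Reactants: 9 [(2R,3R)-2-methyl-3-{[(5R,6S)-2,2,7,7-tetramethyl-1,3-dioxaspiro[4.5]decan-6-yl]methyl}oxiran-2-yl]methanol
Product: 10 (2S)-2-methyl-4-[(5R,6S)-2,2,7,7-tetramethyl-1,3-dioxaspiro[4.5]decan-6-yl]butane-1,2-diol
Conditions: LiAlH4, THF, 0 °C → rt
Reagents that add atoms: none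
Why: Hydride opening of the 2,3-epoxy alcohol occurs by SN2 attack at the less substituted C3 because C2 is fully substituted, so the C2–O bond is kept and the tertiary carbinol is formed with retention (2S).

Step 9
Reactants: 10 (2S)-2-methyl-4-[(5R,6S)-2,2,7,7-tetramethyl-1,3-dioxaspiro[4.5]decan-6-yl]butane-1,2-diol
Product: 12 (2S)-2-methyl-2-{2-[(5R,6S)-2,2,7,7-tetramethyl-1,3-dioxaspiro[4.5]decan-6-yl]ethyl}oxirane, via primary tosylate 11 (not isolated)
Conditions: TsCl, Et3N, Bu2SnO (2 mol %), CH2Cl2, 0 °C → rt; then K2CO3, MeOH, rt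
Reagents that add atoms: none
Why: Tin-catalysed selective sulfonylation of the primary hydroxyl is followed by 3-exo-tet closure (intramolecular Williamson etherification) by the tertiary alkoxide; no bond to C2 is broken, so its configuration is retained.

Step 10
Reactants: 12 (2S)-2-methyl-2-{2-[(5R,6S)-2,2,7,7-tetramethyl-1,3-dioxaspiro[4.5]decan-6-yl]ethyl}oxirane
Product: 14 (2S)-1-(diphenylphosphoryl)-2-methyl-4-[(5R,6S)-2,2,7,7-tetramethyl-1,3-dioxaspiro[4.5]decan-6-yl]butan-2-ol, via hydroxy phosphine 13 (not isolated)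
Conditions: KPPh2 (0.5 M in THF), THF, −20 → 0 °C; then 30 % H2O2, 0 °C
Reagents that add atoms: potassium diphenylphosphide [K+].[P-](c1ccccc1)c1ccccc1; hydrogen peroxide OO
Why: SN2 opening of the terminal epoxide at CH2 by the phosphide and oxidation at phosphorus give the β-hydroxy phosphine oxide used in Horner–Wittig chemistry, with C2 untouched.

Step 11
Reactants: 15 2,6-difluoro-4-methylbenzaldehyde
Product: 16 2-fluoro-4-methyl-6-[2-(trimethylsilyl)ethoxy]benzaldehyde
Conditions: Me3SiCH2CH2OH, NaH, THF, 0 °C → rt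
Reagents that add atoms: 2-(trimethylsilyl)ethanol C[Si](C)(C)CCO
Why: SNAr at a fluorine ortho to the formyl group should stop after one substitution because the new alkoxy group deactivates the ring; the second fluorine is kept for the key step.

Step 12
Reactants: 14 (2S)-1-(diphenylphosphoryl)-2-methyl-4-[(5R,6S)-2,2,7,7-tetramethyl-1,3-dioxaspiro[4.5]decan-6-yl]butan-2-ol; 16 2-fluoro-4-methyl-6-[2-(trimethylsilyl)ethoxy]benzaldehyde
Product: 19 trimethyl[2-({(2S)-2,7-dimethyl-2-[2-((5R,6S)-2,2,7,7-tetramethyl-1,3-dioxaspiro[4.5]decan-6-yl)ethyl]-2H-chromen-5-yl}oxy)ethyl]silane, via aryl ether aldehyde 17 (not isolated), via hydroxy phosphine oxide 18 (not isolated)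
Conditions: KHMDS (1.05 equiv), THF, −40 °C; 16, −40 → 0 °C; then KHMDS (1.2 equiv), −78 → 45 °C
Reagents that add atoms: none
Why: Proposed new method: the potassium alkoxide of 14 displaces fluoride from 16 (SNAr, activated by the ortho formyl group) to give 17; a second equivalent of base then removes a proton next to phosphorus, the carbanion adds to the formyl group within the molecule to give the oxido phosphine oxide 18, and syn-elimination of potassium diphenylphosphinate (Horner–Wittig) forms C3=C4. The closest known reactions are the SNAr of tertiary alkoxides with 2-fluorobenzaldehydes, the Horner–Wittig olefination, and the Schweizer 2H-chromene synthesis, in which the same kind of β-aryloxy phosphorus-stabilised carbanion closes onto an ortho formyl group. The only ring closed is ring B, by 6-exo-trig addition of the C3 carbanion to the C4 carbonyl, after the O1–C8a bond has joined the two fragments. No new stereocenter survives: C3 and C4 of 18 are lost on elimination, the cis ring alkene is fixed by the six-membered ring, and C2 keeps its S configuration because its C–O bond is never broken. The step needs O-arylation to come before collapse of the oxido phosphine oxide of 14 to a 1,1-disubstituted alkene, which the low temperature of the first stage should secure since that elimination needs warming. It also needs ring closure to beat β-elimination of the aryloxide from the carbanion of 17, which the adjacent formyl group should secure.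

Step 13
Reactants: 19 trimethyl[2-({(2S)-2,7-dimethyl-2-[2-((5R,6S)-2,2,7,7-tetramethyl-1,3-dioxaspiro[4.5]decan-6-yl)ethyl]-2H-chromen-5-yl}oxy)ethyl]silane
Product: 21 (1R,2S)-2-{2-[(2S)-5-hydroxy-2,7-dimethyl-2H-chromen-2-yl]ethyl}-1-(hydroxymethyl)-3,3-dimethylcyclohexan-1-ol, via acetonide phenol 20 (not isolated)
Conditions: TBAF (1 M in THF), 60 °C; then AcOH/H2O (3:1), 45 °C
Reagents that add atoms: none
Why: Fluoride-induced fragmentation of the 2-(trimethylsilyl)ethyl aryl ether frees the phenol, and hydrolysis of the isopropylidene ketal in weak acid frees the diol; weak acid is chosen because the electron-rich chromene is acid-sensitive, and no stereocenter is touched.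

**Compound list**

1 | 3-methylcyclohex-2-en-1-one | CC1=CC(=O)CCC1 | starting material
2 | 3,3-dimethylcyclohex-1-en-1-yl prop-2-en-1-yl carbonate | C=CCOC(=O)OC1=CC(C)(C)CCC1 | intermediate
3 | (2S)-3,3-dimethyl-2-(prop-2-en-1-yl)cyclohexan-1-one | C=CC[C@@H]1C(=O)CCCC1(C)C | intermediate
4 | (1R,2S)-1-{[dimethyl(propan-2-yloxy)silyl]methyl}-3,3-dimethyl-2-(prop-2-en-1-yl)cyclohexan-1-ol | C=CC[C@H]1C(C)(C)CCC[C@]1(O)C[Si](C)(C)OC(C)C | intermediate
5 | (1R,2S)-1-(hydroxymethyl)-3,3-dimethyl-2-(prop-2-en-1-yl)cyclohexan-1-ol | C=CC[C@H]1C(C)(C)CCC[C@]1(O)CO | intermediate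
6 | (5R,6S)-2,2,7,7-tetramethyl-6-(prop-2-en-1-yl)-1,3-dioxaspiro[4.5]decane | C=CC[C@H]1C(C)(C)CCC[C@]12COC(C)(C)O2 | intermediate
7 | (2E)-2-methyl-4-[(5R,6S)-2,2,7,7-tetramethyl-1,3-dioxaspiro[4.5]decan-6-yl]but-2-enal | O=C/C(C)=C/C[C@H]1C(C)(C)CCC[C@]12COC(C)(C)O2 | intermediate
8 | (2E)-2-methyl-4-[(5R,6S)-2,2,7,7-tetramethyl-1,3-dioxaspiro[4.5]decan-6-yl]but-2-en-1-ol | OC/C(C)=C/C[C@H]1C(C)(C)CCC[C@]12COC(C)(C)O2 | intermediate
9 | [(2R,3R)-2-methyl-3-{[(5R,6S)-2,2,7,7-tetramethyl-1,3-dioxaspiro[4.5]decan-6-yl]methyl}oxiran-2-yl]methanol | OC[C@@]1(C)O[C@@H]1C[C@H]2C(C)(C)CCC[C@]23COC(C)(C)O3 | intermediate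
10 | (2S)-2-methyl-4-[(5R,6S)-2,2,7,7-tetramethyl-1,3-dioxaspiro[4.5]decan-6-yl]butane-1,2-diol | O[C@@](C)(CC[C@H]1C(C)(C)CCC[C@]12COC(C)(C)O2)CO | intermediate
11 | (2S)-2-hydroxy-2-methyl-4-[(5R,6S)-2,2,7,7-tetramethyl-1,3-dioxaspiro[4.5]decan-6-yl]butyl 4-methylbenzenesulfonate | O[C@@](C)(CC[C@H]1C(C)(C)CCC[C@]12COC(C)(C)O2)COS(=O)(=O)c1ccc(C)cc1 | intermediate
12 | (2S)-2-methyl-2-{2-[(5R,6S)-2,2,7,7-tetramethyl-1,3-dioxaspiro[4.5]decan-6-yl]ethyl}oxirane | C[C@]1(CC[C@H]2C(C)(C)CCC[C@]23COC(C)(C)O3)CO1 | intermediate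
13 | (2S)-1-(diphenylphosphanyl)-2-methyl-4-[(5R,6S)-2,2,7,7-tetramethyl-1,3-dioxaspiro[4.5]decan-6-yl]butan-2-ol | O[C@@](C)(CC[C@H]1C(C)(C)CCC[C@]12COC(C)(C)O2)CP(c1ccccc1)c1ccccc1 | intermediate
14 | (2S)-1-(diphenylphosphoryl)-2-methyl-4-[(5R,6S)-2,2,7,7-tetramethyl-1,3-dioxaspiro[4.5]decan-6-yl]butan-2-ol | O[C@@](C)(CC[C@H]1C(C)(C)CCC[C@]12COC(C)(C)O2)CP(=O)(c1ccccc1)c1ccccc1 | intermediate
15 | 2,6-difluoro-4-methylbenzaldehyde | Cc1cc(F)c(C=O)c(F)c1 | starting material
16 | 2-fluoro-4-methyl-6-[2-(trimethylsilyl)ethoxy]benzaldehyde | Cc1cc(F)c(C=O)c(OCC[Si](C)(C)C)c1 | intermediate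
17 | 2-({(2S)-1-(diphenylphosphoryl)-2-methyl-4-[(5R,6S)-2,2,7,7-tetramethyl-1,3-dioxaspiro[4.5]decan-6-yl]butan-2-yl}oxy)-4-methyl-6-[2-(trimethylsilyl)ethoxy]benzaldehyde | Cc1cc(OCC[Si](C)(C)C)c(C=O)c(c1)O[C@@](C)(CC[C@H]1C(C)(C)CCC[C@]12COC(C)(C)O2)CP(=O)(c1ccccc1)c1ccccc1 | intermediate
18 | (2S)-3-(diphenylphosphoryl)-2,7-dimethyl-2-{2-[(5R,6S)-2,2,7,7-tetramethyl-1,3-dioxaspiro[4.5]decan-6-yl]ethyl}-5-[2-(trimethylsilyl)ethoxy]-3,4-dihydro-2H-chromen-4-ol (C3 and C4 epimers) | Cc1cc(OCC[Si](C)(C)C)c2c(c1)O[C@@](C)(CC[C@H]1C(C)(C)CCC[C@]13COC(C)(C)O3)C(C2O)P(=O)(c1ccccc1)c1ccccc1 | intermediate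
19 | trimethyl[2-({(2S)-2,7-dimethyl-2-[2-((5R,6S)-2,2,7,7-tetramethyl-1,3-dioxaspiro[4.5]decan-6-yl)ethyl]-2H-chromen-5-yl}oxy)ethyl]silane | Cc1cc(OCC[Si](C)(C)C)c2c(c1)O[C@@](C)(CC[C@H]1C(C)(C)CCC[C@]13COC(C)(C)O3)C=C2 | intermediate
20 | (2S)-2,7-dimethyl-2-{2-[(5R,6S)-2,2,7,7-tetramethyl-1,3-dioxaspiro[4.5]decan-6-yl]ethyl}-2H-chromen-5-ol | Cc1cc(O)c2c(c1)O[C@@](C)(CC[C@H]1C(C)(C)CCC[C@]13COC(C)(C)O3)C=C2 | intermediate
21 | (1R,2S)-2-{2-[(2S)-5-hydroxy-2,7-dimethyl-2H-chromen-2-yl]ethyl}-1-(hydroxymethyl)-3,3-dimethylcyclohexan-1-ol | Cc1cc(O)c2c(c1)O[C@@](C)(CC[C@H]1C(C)(C)CCC[C@]1(O)CO)C=C2 | target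

**Totals**

Total step count: 13. Longest linear sequence: 12 steps (steps 1–10, 12 and 13); step 11 is the one-step branch to the arene.

**Steps most likely to fail**

Step 12 (proposed new method). Two processes may go wrong. The potassium alkoxide of 14 may collapse by Horner–Wittig elimination to a 1,1-disubstituted alkene before it is arylated. The phosphorus-stabilised carbanion of 17 may also expel the aryloxide by β-elimination faster than it closes onto the formyl group. The fallback uses known chemistry, sets out from epoxide 12 and comes back at 19. One-carbon homologation of 12 with dimethylsulfonium methylide (Me3S+ I−, n-BuLi, THF, −10 °C → rt) should give the vinyl carbinol F1. Its potassium alkoxide (KHMDS, THF, 0 °C) displaces fluoride from 16 to give the aryl ether aldehyde F2. Wittig methylenation (Ph3P=CH2, THF, 0 °C) gives the diene F3. Ring-closing metathesis (second-generation Grubbs catalyst, CH2Cl2, 40 °C) then closes ring B to 19. In this fallback the aryl ether bond and the ring alkene are made in separate operations.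

Step 2. Facial discrimination of the hindered enolate next to the quaternary carbon may be poor, which would lower the enantiomeric purity at the ring stereocenter and give diastereomers after step 7; crystallisation of 14 is the natural point to upgrade purity. The fallback sets out from 1 and comes back at 3. Conjugate addition of Me2CuLi and trapping of the enolate with allyl bromide (HMPA) gives the racemic allyl ketone F4. Asymmetric hydrogenation under dynamic kinetic resolution (RuCl2[(S)-xylbinap][(S)-daipen] or its enantiomer, t-BuOK, i-PrOH, H2 at 8 atm) should give the cis alcohol F5, since the α-center epimerises under the basic conditions and the isolated alkene is not reduced. Dess–Martin oxidation, which is neutral, returns 3.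

Step 3. The Grignard reagent may enolise the hindered ketone instead of adding, and facial selectivity of the addition may be incomplete. The fallback sets out from 3 and comes back at 5. Epoxidation with dimethylsulfonium methylide (Me3S+ I−, KHMDS, THF, 0 °C) should deliver the methylene group equatorially for the same steric reason and give the spiro epoxide F6. Opening at the CH2 carbon with hydroxide (KOH, DMSO/H2O, 90 °C) leaves the tertiary C–O bond intact and gives 5.

**Further compounds**

F1 | step 12 | (3S)-3-methyl-5-[(5R,6S)-2,2,7,7-tetramethyl-1,3-dioxaspiro[4.5]decan-6-yl]pent-1-en-3-ol | O[C@@](C)(CC[C@H]1C(C)(C)CCC[C@]12COC(C)(C)O2)C=C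
F2 | step 12 | 4-methyl-2-({(3S)-3-methyl-5-[(5R,6S)-2,2,7,7-tetramethyl-1,3-dioxaspiro[4.5]decan-6-yl]pent-1-en-3-yl}oxy)-6-[2-(trimethylsilyl)ethoxy]benzaldehyde | Cc1cc(OCC[Si](C)(C)C)c(C=O)c(c1)O[C@@](C)(CC[C@H]1C(C)(C)CCC[C@]12COC(C)(C)O2)C=C
F3 | step 12 | {2-[2-ethenyl-5-methyl-3-({(3S)-3-methyl-5-[(5R,6S)-2,2,7,7-tetramethyl-1,3-dioxaspiro[4.5]decan-6-yl]pent-1-en-3-yl}oxy)phenoxy]ethyl}(trimethyl)silane | Cc1cc(OCC[Si](C)(C)C)c(C=C)c(c1)O[C@@](C)(CC[C@H]1C(C)(C)CCC[C@]12COC(C)(C)O2)C=C
F4 | step 2 | rac-3,3-dimethyl-2-(prop-2-en-1-yl)cyclohexan-1-one | C=CCC1C(=O)CCCC1(C)C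
F5 | step 2 | (1R,2S)-3,3-dimethyl-2-(prop-2-en-1-yl)cyclohexan-1-ol | C=CC[C@@H]1[C@H](O)CCCC1(C)C
F6 | step 3 | (3R,4S)-5,5-dimethyl-4-(prop-2-en-1-yl)-1-oxaspiro[2.5]octane | C=CC[C@H]1C(C)(C)CCC[C@]12CO2
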